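**Plan**

1. Retrosynthesis: cut the C15–O ester bond (diterpene alcohol plus an ω-silyloxy C30 acid, itself cut into C14 and C16 halves). Then cut C14–C15 and C13–CH3 (alkyne carbometalation), C9–C11, the ring A bond C3–C4, and C10–C1 and C10–CH3, which leads back to (S)-(+)-carvone.
2. Forward: ring B is the ring of carvone; two enolate alkylations build the quaternary C10; ring A arises in step 5. The C9 side chain follows (Grignard addition, oxidative 1,3-transposition, Li/NH3 reduction with enolate triflation, triflate reduction, alkyne, carboalumination), then esterification and desilylation.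
3. Enabling feature: in ring A the gem-dimethyl carbon C4 lies between the carbinol carbon C3 and the ring-fusion carbon C5. C4 with one of its methyls is therefore the Markovnikov radical of carvone's isopropenyl group, and C3 is an aldehyde carbon. The C8 methyl, the C7=C8 alkene and the C5 stereocentre of ring B are those of carvone.
4. Stereochemistry: C5 is bought with (S)-carvone; C10 is set by alkylation anti to the isopropenyl group; C3 and the trans ring fusion arise in step 5 under substrate control; C9 is set by axial protonation anti to the angular methyl; 13E comes from syn-carboalumination.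

Key step: step 5

Remark: labdane numbering is used for the terpenoid carbons throughout; the target belongs to the ent-labdane series (3-OH equatorial, cis to the C10 methyl) and carries a 30-hydroxytriacontanoyl group.

**Route**

Step 1
Reactants: 1 (S)-(+)-carvone
Product: 3 6-methylcarvone (mixture of C6 epimers), via lithium enolate 2 (not isolated)
Conditions: LiN(i-Pr)2 (1.05 equiv), THF, −78 °C; then MeI, −78 → 0 °C
Reagents that add atoms: iodomethane, CI
Why: kinetic deprotonation at the only sp3 α-carbon gives the cross-conjugated enolate, which is C-methylated (enolate alkylation); the new centre need not be controlled because it becomes planar again in step 2.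

Step 2
Reactants: 3 6-methylcarvone
Product: 5 6-allyl-6-methylcarvone (allyl trans and methyl cis to the isopropenyl group), via lithium enolate 4 (not isolated)
Conditions: LiN(i-Pr)2 (1.1 equiv), THF, −78 → 0 °C; then allyl bromide, DMPU, −78 °C → rt
Reagents that add atoms: allyl bromide, C=CCBr
Why: enolate allylation; the tetrasubstituted enolate is attacked on the face anti to the neighbouring isopropenyl group, which sets the quaternary C10 with the three-carbon arm (future C1–C3) trans to the future C4.

Step 3
Reactants: 5 6-allyl-6-methylcarvone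
Product: 7 6-(3-hydroxypropyl)-6-methylcarvone, via catechol boronate 6 (not isolated)
Conditions: catecholborane (1.2 equiv), RhCl(PPh3)3 (2 mol %), THF, 0 °C → rt; then 30 % H2O2, pH 7 phosphate buffer, 0 °C → rt
Reagents that add atoms: hydrogen peroxide, OO
Why: rhodium-catalysed anti-Markovnikov hydroboration is selective for the monosubstituted alkene over the 1,1-disubstituted and trisubstituted alkenes and tolerates the hindered enone, and neutral peroxide oxidises the C–B bond without epoxidising the enone.

Step 4
Reactants: 7 6-(3-hydroxypropyl)-6-methylcarvone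
Product: 8 keto aldehyde 6-(3-oxopropyl)-6-methylcarvone
Conditions: Dess–Martin periodinane (1.2 equiv), CH2Cl2, 0 °C → rt
Reagents that add atoms: none
Why: Dess–Martin oxidation of a primary alcohol stops at the aldehyde and leaves the alkenes and the enone untouched.

Step 5
Reactants: 8 keto aldehyde
Product: 11 ent-3β-hydroxy-11-nordrim-7-en-9-one (trans-fused; 3-OH equatorial and cis to the C10 methyl), via tertiary radical 9 (not isolated), via alkoxyl radical 10 (not isolated)
Conditions: Fe(acac)3 (1.0 equiv), PhSiH3 (2.5 equiv), EtOH, 60 °C, 0.02 M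
Reagents that add atoms: none
Why: The iron hydride formed from Fe(acac)3 and PhSiH3 in ethanol transfers a hydrogen atom to the CH2 terminus of the isopropenyl group (Markovnikov MHAT), which makes that carbon the second C4 methyl and leaves the tertiary radical 9 at C4; 9 adds to the aldehyde carbon C3, and the alkoxyl radical 10 is reduced by divalent iron and protonated by ethanol. The closest known reaction type is the iron-hydride-initiated reductive radical cyclisation of alkene-tethered ketones, together with the intermolecular MHAT coupling of unactivated alkenes with aldehydes. Ring A closes in the 6-exo-trig mode onto the C=O group through a chair transition state. C3 is the only new stereocentre and is set by the substrate: the carbonyl oxygen should take the pseudo-equatorial position of the chair, away from the axial hydrogens on C1 and C5, so the hydroxyl ends equatorial and cis to the angular methyl, and reversibility of the closure (β-scission of 10) works in the same direction; the trans ring fusion is relayed, because the radical arm on C5 and the aldehyde arm on C10 are trans on ring B and can only meet in the trans-fused chair. The step needs hydrogen atom transfer to the 1,1-disubstituted alkene in the presence of the trisubstituted enone alkene, which the higher reactivity of electron-rich 1,1-disubstituted alkenes secures, and ring closure faster than reduction of 9 or its intermolecular Giese addition, which the fast 6-exo attack on an aldehyde and high dilution secure; the radical cannot reach the enone because a four-membered ring would result.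

Step 6
Reactants: 11 ent-3β-hydroxy-11-nordrim-7-en-9-one
Product: 12 ent-3β-(tert-butyldimethylsilyloxy)-11-nordrim-7-en-9-one
Conditions: TBSCl (1.5 equiv), imidazole (3 equiv), DMAP (cat.), DMF, 40 °C
Reagents that add atoms: tert-butyldimethylsilyl chloride, CC(C)(C)[Si](C)(C)Cl
Why: imidazole-promoted silylation protects the C3 hydroxyl against the Grignard reagent and the chromium oxidant of the next two steps and carries it to the last step.

Step 7
Reactants: 12 ent-3β-(tert-butyldimethylsilyloxy)-11-nordrim-7-en-9-one
Product: 13 tertiary allylic alcohol: 9-hydroxy-9-[2-(1,3-dioxan-2-yl)ethyl] adduct of 12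
Conditions: BrMgCH2CH2(1,3-dioxan-2-yl) (0.5 M in THF, 3 equiv), LaCl3·2LiCl (0.3 equiv), THF, 0 °C → rt; aq. NH4Cl
Reagents that add atoms: [2-(1,3-dioxan-2-yl)ethyl]magnesium bromide, Br[Mg]CCC1OCCCO1
Why: Grignard 1,2-addition to the non-enolisable, hindered C9 ketone from the face anti to the angular methyl brings in C11–C13; the configuration of the new carbinol centre is of no consequence because it is erased in step 8.

Step 8
Reactants: 13 tertiary allylic alcohol
Product: 14 ent-3β-(tert-butyldimethylsilyloxy)-7-oxo-14,15,16-trinorlabd-8-en-13-al propane-1,3-diyl acetal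
Conditions: pyridinium chlorochromate [C5H5NH][CrO3Cl] (3 equiv), 4 Å molecular sieves, CH2Cl2, rt
Reagents that add atoms: pyridinium chlorochromate, [O-][Cr](=O)(=O)Cl.c1cc[nH+]cc1
Why: Babler–Dauben oxidative 1,3-transposition: the tertiary allylic chromate ester rearranges suprafacially to the C7 chromate, which is oxidised to the 8-en-7-one, so that C11 now sits on an sp2 C9 and C7 carries an oxygen taken from the chromate.

Step 9
Reactants: 14 8-en-7-one
Product: 16 C7 enol triflate (C7=C8; H9 trans and side chain cis to the C10 methyl), via lithium enolate 15 (not isolated)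
Conditions: Li (2.2 equiv), t-BuOH (1.0 equiv), NH3/THF, −78 °C; NH3 evaporated; then PhNTf2 (1.5 equiv), THF, 0 °C → rt
Reagents that add atoms: N-phenylbis(trifluoromethanesulfonimide), O=S(=O)(N(c1ccccc1)S(=O)(=O)C(F)(F)F)C(F)(F)F
Why: dissolving-metal (Birch-type) reduction of the enone protonates the β-carbon C9 axially on the face anti to the angular C10 methyl, the only protonation that keeps ring B chair-like, which sets C9, and the regiodefined C7 enolate is trapped as its enol triflate.

Step 10
Reactants: 16 C7 enol triflate
Product: 17 ent-3β-(tert-butyldimethylsilyloxy)-14,15,16-trinorlabd-7-en-13-al propane-1,3-diyl acetal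
Conditions: Pd(OAc)2 (5 mol %), PPh3 (10 mol %), HCO2H (2 equiv), n-Bu3N (3 equiv), DMF, 60 °C
Reagents that add atoms: none
Why: palladium-catalysed formate reduction of an enol triflate (oxidative addition to zerovalent palladium, formate exchange, decarboxylation, reductive elimination) replaces OTf by H without moving the C7=C8 double bond or touching C9.

Step 11
Reactants: 17 Δ7 acetal
Product: 18 ent-3β-(tert-butyldimethylsilyloxy)-14,15,16-trinorlabd-7-en-13-al
Conditions: TsOH·H2O (0.2 equiv), acetone/H2O (10:1), 50 °C
Reagents that add atoms: water, O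
Why: acid-catalysed acetal hydrolysis frees the C13 aldehyde, while the hindered secondary silyl ether next to the gem-dimethyl group and the trisubstituted alkene should survive these mild conditions.

Step 12
Reactants: 18 C13 aldehyde
Product: 19 ent-3β-(tert-butyldimethylsilyloxy)-15,16-dinorlabd-7-en-13-yne
Conditions: dimethyl (1-diazo-2-oxopropyl)phosphonate (1.5 equiv), K2CO3 (2 equiv), MeOH/THF, 0 °C → rt
Reagents that add atoms: dimethyl (1-diazo-2-oxopropyl)phosphonate, COP(=O)(OC)C(=[N+]=[N-])C(C)=O
Why: Ohira–Bestmann (Seyferth–Gilbert) homologation converts the aldehyde into the terminal alkyne with one added carbon (C14) under mild base, and no stereocentre is adjacent.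

Step 13
Reactants: 19 terminal alkyne
Product: 22 ent-3β-(tert-butyldimethylsilyloxy)labda-7,13E-dien-15-ol, via alkenylalane 20 (not isolated), via lithium alanate 21 (not isolated)
Conditions: AlMe3 (2.5 equiv), Cp2ZrCl2 (0.25 equiv), CH2Cl2, 0 °C → rt; volatiles removed; n-BuLi (1.1 equiv), THF/hexane, −78 °C; then (CH2O)n (5 equiv), −78 °C → rt
Reagents that add atoms: trimethylaluminium, C[Al](C)C; paraformaldehyde (as formaldehyde), C=O
Why: Negishi zirconium-catalysed carboalumination adds CH3 and Al syn across the terminal alkyne with the methyl on C13, and the alanate is hydroxymethylated by formaldehyde with retention, which fixes the 13E geometry and gives the primary allylic alcohol.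

Step 14
Reactants: 23 tetradecane-1,14-diol
Product: 24 14-bromotetradecan-1-ol
Conditions: 48 % aq. HBr (1.1 equiv), toluene, reflux
Reagents that add atoms: hydrogen bromide, Br
Why: monobromination of a symmetrical α,ω-diol (substitution of the protonated alcohol by bromide) in a two-phase system, in which the bromo alcohol passes into toluene and reacts a second time much more slowly.

Step 15
Reactants: 24 14-bromotetradecan-1-ol
Product: 25 (14-bromotetradecyloxy)(tert-butyl)dimethylsilane
Conditions: TBSCl (1.2 equiv), imidazole (2 equiv), CH2Cl2, rt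
Reagents that add atoms: tert-butyldimethylsilyl chloride, CC(C)(C)[Si](C)(C)Cl
Why: silylation of the primary alcohol masks the hydroxyl for Grignard formation.

Step 16
Reactants: 25 (14-bromotetradecyloxy)(tert-butyl)dimethylsilane; 26 16-bromohexadecanoic acid
Product: 29 30-(tert-butyldimethylsilyloxy)triacontanoic acid, via Grignard reagent 27 (not isolated), via magnesium carboxylate 28 (not isolated)
Conditions: 25, Mg, THF, 45 °C; separately 26, MeMgCl (1.0 equiv), THF, −20 °C; the two solutions combined (1.5 equiv of 27), Li2CuCl4 (3 mol %), THF, −20 °C → rt; cold 0.5 M HCl work-up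
Reagents that add atoms: none
Why: copper-catalysed sp3–sp3 cross-coupling of a primary alkyl Grignard reagent with a primary alkyl bromide joins the C14 and C16 halves, while the acid is masked in the flask as its magnesium carboxylate, which is inert at low temperature.

Step 17
Reactants: 22 ent-3β-(tert-butyldimethylsilyloxy)labda-7,13E-dien-15-ol; 29 30-(tert-butyldimethylsilyloxy)triacontanoic acid
Product: 30 ent-3β-(tert-butyldimethylsilyloxy)labda-7,13E-dien-15-yl 30-(tert-butyldimethylsilyloxy)triacontanoate
Conditions: 29 (1.2 equiv), EDC·HCl (1.5 equiv), DMAP (0.3 equiv), CH2Cl2, rt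
Reagents that add atoms: none
Why: Steglich esterification acylates the only free hydroxyl, the primary allylic C15–OH, under neutral conditions without allylic transposition.

Step 18
Reactants: 30 bis-silyl ester
Product: 31 ent-3β-hydroxylabda-7,13E-dien-15-yl 30-hydroxytriacontanoate (target)
Conditions: HF·pyridine, pyridine/THF, 0 °C → rt
Reagents that add atoms: none
Why: fluoride-mediated cleavage of both silyl ethers with buffered HF·pyridine should leave the allylic ester and the two trisubstituted alkenes intact and release the target.

**Compound list**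

1 | (S)-(+)-carvone, (5S)-2-methyl-5-(prop-1-en-2-yl)cyclohex-2-en-1-one | CC1=CC[C@@H](CC1=O)C(C)=C | starting material
2 | lithium enolate of 1 (cross-conjugated, C1–O−, C1=C6) | CC1=CC[C@H](C(C)=C)C=C1[O-].[Li+] | intermediate (not isolated)
3 | 6-methylcarvone, (5S)-2,6-dimethyl-5-(prop-1-en-2-yl)cyclohex-2-en-1-one, mixture of C6 epimers | CC1=CC[C@H](C(C)=C)C(C)C1=O | intermediate
4 | lithium enolate of 3 | CC1=CC[C@H](C(C)=C)C(C)=C1[O-].[Li+] | intermediate (not isolated)
5 | 6-allyl-6-methylcarvone, allyl trans and methyl cis to the isopropenyl group | CC1=CC[C@H](C(C)=C)[C@@](C)(CC=C)C1=O | intermediate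
6 | B-alkyl catecholborane from 5 (boron on the terminal carbon of the former allyl group) | CC1=CC[C@H](C(C)=C)[C@@](C)(CCCB2Oc3ccccc3O2)C1=O | intermediate (not isolated)
7 | 6-(3-hydroxypropyl)-6-methylcarvone, configuration as in 5 | CC1=CC[C@H](C(C)=C)[C@@](C)(CCCO)C1=O | intermediate
8 | keto aldehyde, 6-(3-oxopropyl)-6-methylcarvone, configuration as in 5 | CC1=CC[C@H](C(C)=C)[C@@](C)(CCC=O)C1=O | intermediate
9 | tertiary C4 radical (2-propyl radical on C5 of 8) | CC1=CC[C@H]([C](C)C)[C@@](C)(CCC=O)C1=O | intermediate (not isolated)
10 | C3 alkoxyl radical of 11 | CC1=CC[C@@H]2C(C)(C)[C@H]([O])CC[C@@]2(C)C1=O | intermediate (not isolated)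
11 | ent-3β-hydroxy-11-nordrim-7-en-9-one; trans-fused 6-hydroxy-2,5,5,8a-tetramethyl-4a,5,6,7,8,8a-hexahydronaphthalen-1(4H)-one, OH equatorial and cis to the angular methyl | CC1=CC[C@@H]2C(C)(C)[C@H](O)CC[C@@]2(C)C1=O | intermediate
12 | 3-O-tert-butyldimethylsilyl ether of 11 | CC1=CC[C@@H]2C(C)(C)[C@H](O[Si](C)(C)C(C)(C)C)CC[C@@]2(C)C1=O | intermediate
13 | 9-hydroxy-9-[2-(1,3-dioxan-2-yl)ethyl] adduct of 12 (side chain anti to the C10 methyl) | CC1=CC[C@@H]2C(C)(C)[C@H](O[Si](C)(C)C(C)(C)C)CC[C@@]2(C)[C@@]1(O)CCC3OCCCO3 | intermediate
14 | ent-3β-(tert-butyldimethylsilyloxy)-7-oxo-14,15,16-trinorlabd-8-en-13-al propane-1,3-diyl acetal | CC=1C(=O)C[C@@H]2C(C)(C)[C@H](O[Si](C)(C)C(C)(C)C)CC[C@@]2(C)C=1CCC3OCCCO3 | intermediate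
15 | lithium C7 enolate (C7=C8), H9 trans to the C10 methyl | CC1=C([O-])C[C@@H]2C(C)(C)[C@H](O[Si](C)(C)C(C)(C)C)CC[C@@]2(C)[C@@H]1CCC3OCCCO3.[Li+] | intermediate (not isolated)
16 | C7 enol triflate of the 7-oxo acetal (C7=C8), side chain on C9 cis to the C10 methyl | CC1=C(OS(=O)(=O)C(F)(F)F)C[C@@H]2C(C)(C)[C@H](O[Si](C)(C)C(C)(C)C)CC[C@@]2(C)[C@@H]1CCC3OCCCO3 | intermediate
17 | ent-3β-(tert-butyldimethylsilyloxy)-14,15,16-trinorlabd-7-en-13-al propane-1,3-diyl acetal | CC1=CC[C@@H]2C(C)(C)[C@H](O[Si](C)(C)C(C)(C)C)CC[C@@]2(C)[C@@H]1CCC3OCCCO3 | intermediate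
18 | ent-3β-(tert-butyldimethylsilyloxy)-14,15,16-trinorlabd-7-en-13-al | CC1=CC[C@@H]2C(C)(C)[C@H](O[Si](C)(C)C(C)(C)C)CC[C@@]2(C)[C@@H]1CCC=O | intermediate
19 | ent-3β-(tert-butyldimethylsilyloxy)-15,16-dinorlabd-7-en-13-yne | CC1=CC[C@@H]2C(C)(C)[C@H](O[Si](C)(C)C(C)(C)C)CC[C@@]2(C)[C@@H]1CCC#C | intermediate
20 | (E)-alkenyl(dimethyl)alane (Al on C14, new methyl on C13) | CC1=CC[C@@H]2C(C)(C)[C@H](O[Si](C)(C)C(C)(C)C)CC[C@@]2(C)[C@@H]1CC/C(C)=C/[Al](C)C | intermediate (not isolated)
21 | lithium (E)-alkenyl(butyl)dimethylalanate | CC1=CC[C@@H]2C(C)(C)[C@H](O[Si](C)(C)C(C)(C)C)CC[C@@]2(C)[C@@H]1CC/C(C)=C/[Al-](C)(C)CCCC.[Li+] | intermediate (not isolated)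
22 | ent-3β-(tert-butyldimethylsilyloxy)labda-7,13E-dien-15-ol | CC1=CC[C@@H]2C(C)(C)[C@H](O[Si](C)(C)C(C)(C)C)CC[C@@]2(C)[C@@H]1CC/C(C)=C/CO | intermediate
23 | tetradecane-1,14-diol | OCCCCCCCCCCCCCCO | starting material
24 | 14-bromotetradecan-1-ol | OCCCCCCCCCCCCCCBr | intermediate
25 | (14-bromotetradecyloxy)(tert-butyl)dimethylsilane | CC(C)(C)[Si](C)(C)OCCCCCCCCCCCCCCBr | intermediate
26 | 16-bromohexadecanoic acid | OC(=O)CCCCCCCCCCCCCCCBr | starting material
27 | [14-(tert-butyldimethylsilyloxy)tetradecyl]magnesium bromide | CC(C)(C)[Si](C)(C)OCCCCCCCCCCCCCC[Mg]Br | intermediate (not isolated)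
28 | chloromagnesium 16-bromohexadecanoate | [O-]C(=O)CCCCCCCCCCCCCCCBr.[Mg+2].[Cl-] | intermediate (not isolated)
29 | 30-(tert-butyldimethylsilyloxy)triacontanoic acid | OC(=O)CCCCCCCCCCCCCCCCCCCCCCCCCCCCCO[Si](C)(C)C(C)(C)C | intermediate
30 | ent-3β-(tert-butyldimethylsilyloxy)labda-7,13E-dien-15-yl 30-(tert-butyldimethylsilyloxy)triacontanoate | CC1=CC[C@@H]2C(C)(C)[C@H](O[Si](C)(C)C(C)(C)C)CC[C@@]2(C)[C@@H]1CC/C(C)=C/COC(=O)CCCCCCCCCCCCCCCCCCCCCCCCCCCCCO[Si](C)(C)C(C)(C)C | intermediate
31 | ent-3β-hydroxylabda-7,13E-dien-15-yl 30-hydroxytriacontanoate (CNP0303636.1) | CC1=CC[C@@H]2C(C)(C)[C@H](O)CC[C@@]2(C)[C@@H]1CC/C(C)=C/COC(=O)CCCCCCCCCCCCCCCCCCCCCCCCCCCCCO | target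

**Step count**

Total steps: 18. Longest linear sequence: 15 (steps 1–13, 17, 18); the acid is made in 3 steps (14–16).

**Steps most likely to fail**

1. Step 5. The tertiary radical may be reduced before it cyclises, the closure onto the aldehyde may revert by β-scission of the alkoxyl radical, and the two faces of the carbonyl group may be poorly differentiated at C3. The fallback sets out from 8 and comes back at 11. The aldehyde of 8 is converted into the nitrile with I2 and aqueous NH3 in THF, giving the keto nitrile F1. Under the same Fe(acac)3/PhSiH3 conditions the C4 radical adds 6-exo to the nitrile; the iminyl radical does not fragment back, and hydrolysis of the imine on acidic work-up gives the 3,9-dione F2. NaBH4 in MeOH at −40 °C should then reduce only the saturated C3 ketone, by axial hydride delivery, to the equatorial alcohol 11. A C3 epimer mixture from step 5 could be brought to the same point by Dess–Martin oxidation to the 3,9-dione F2.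

2. Step 9. The enone may be over-reduced, proton exchange may scramble the position of the enolate before triflation, and facial control of the protonation at C9 may be incomplete.

3. Step 3. Chemoselectivity may be lost through competing hydroboration of the isopropenyl group or 1,2-reduction of the enone, and the enone may be epoxidised during the oxidative work-up. The fallback sets out from 3 and comes back at 8. Enolate 4 (LiN(i-Pr)2, THF/DMPU) is alkylated with 2-(2-iodoethyl)-1,3-dioxolane, again anti to the isopropenyl group, to give the dioxolane F3. 1 M HCl in THF then unmasks aldehyde 8 directly, so neither hydroboration nor alcohol oxidation is needed.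

**Further compounds**

F1 | step 5 | keto nitrile, 6-(2-cyanoethyl)-6-methylcarvone, configuration as in 5 | CC1=CC[C@H](C(C)=C)[C@@](C)(CCC#N)C1=O
F2 | step 5 | ent-11-nordrim-7-ene-3,9-dione (trans-fused) | CC1=CC[C@@H]2C(C)(C)C(=O)CC[C@@]2(C)C1=O
F3 | step 3 | 6-[2-(1,3-dioxolan-2-yl)ethyl]-6-methylcarvone, configuration as in 5 | CC1=CC[C@H](C(C)=C)[C@@](C)(CCC2OCCO2)C1=O
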